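**Plan**

- Retrosynthetic cuts: first the C8–C(=O) aryl ketone bond (aryl bromide plus a cinnamoyl Weinreb amide), then the C3 carbinol back to a ketone, then the C4–C4a bond together with the C3 carbonyl, and last the O1–C2 ether bond.
- Enabling feature: in the pyran ring O1–C2(CH3)2–C3(O)–C4–C4a, C3 is oxygenated and C4 is bonded to C4a, the only arene carbon ortho to O1 that is free once C8 carries bromine. An aryl 1,1-dimethylpropargyl ether therefore already holds O1, C2, C3 and C4.
- Forward order: phenol O-propargylation, gold-catalysed alkyne oxidation with arene capture (closes the pyran ring, the only ring made), ketone reduction, silylation, aryllithium acylation joining the three-carbon chain, desilylation.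
- Stereochemistry: the single stereocentre, C3 (S), comes from a Corey–Bakshi–Shibata reduction of the chroman-3-one. The E alkene is carried in from p-coumaric acid.

Key step: step 2

Assumption: in the oxazaborolidine reduction the quaternary C2 is taken as the large and the C4 methylene as the small ketone substituent, which makes the (R)-catalyst the one that should give the (S)-alcohol.

**Step 1**
Reactants: 1 2-bromo-5-methoxyphenol; 2 3-chloro-3-methylbut-1-yne
Product: 3 1-bromo-4-methoxy-2-[(2-methylbut-3-yn-2-yl)oxy]benzene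
Conditions: CuCl2·2H2O (0.5 mol %), DBU (1.3 equiv), MeCN, 0 °C
Reagents that add atoms: none
Why: Copper-catalysed propargylic substitution of a tertiary propargylic chloride by a phenoxide is the standard entry to aryl 1,1-dimethylpropargyl ethers, and at 0 °C the ether should not undergo Claisen rearrangement.

**Step 2**
Reactants: 3 1-bromo-4-methoxy-2-[(2-methylbut-3-yn-2-yl)oxy]benzene
Product: 5 8-bromo-5-methoxy-2,2-dimethylchroman-3-one, via α-oxo gold carbene 4 (not isolated)
Conditions: (Me4-t-BuXPhos)AuNTf2 (5 mol %; Me4-t-BuXPhos = 2-(t-Bu2P)-3,4,5,6-tetramethyl-2',4',6'-triisopropylbiphenyl), 2,6-dichloropyridine N-oxide (1.3 equiv, slow addition), 1,2-dichloroethane, rt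
Reagents that add atoms: 2,6-dichloropyridine N-oxide, [O-][n+]1c(Cl)cccc1Cl
Why: The cationic monovalent gold centre binds the terminal alkyne, the N-oxide oxygen adds to the internal carbon and N–O heterolysis expels 2,6-dichloropyridine, leaving α-oxo gold carbene 4 with the carbene on the former terminal carbon, now C4. The closest known reaction type is the gold-catalysed oxidative cyclisation of aryl propargyl ethers to chroman-3-ones. The pyran ring closes by a 6-exo Friedel–Crafts-type attack of C4a on the carbene carbon (the Au=C bond stays outside the new ring), and rearomatisation with protodeauration should give ketone 5. No stereocentre is created. The step needs oxygen delivery to the internal alkyne carbon, which the terminal alkyne dictates, and arene capture that outruns both a second oxidation of the carbene and direct hydroarylation of the alkyne: the short tether, the Thorpe–Ingold effect of the gem-dimethyl group, the bulky biaryl phosphine and the hindered, weakly basic oxidant serve this. The site of attack on the arene is fixed, because bromine blocks the other position ortho to the ether oxygen and the open one is activated by the flanking methoxy and ether oxygens.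

**Step 3**
Reactants: 5 8-bromo-5-methoxy-2,2-dimethylchroman-3-one
Product: 6 (3S)-8-bromo-5-methoxy-2,2-dimethylchroman-3-ol
Conditions: (R)-2-methyl-CBS-oxazaborolidine (15 mol %), BH3·SMe2 (0.7 equiv), THF, −20 °C; MeOH quench, aqueous work-up
Reagents that add atoms: none
Why: In the Corey–Bakshi–Shibata reduction the ketone should bind the oxazaborolidine boron anti to the quaternary C2, so that hydride from the coordinated borane reaches the face that gives the (S)-carbinol at C3 with the (R)-catalyst.

**Step 4**
Reactants: 6 (3S)-8-bromo-5-methoxy-2,2-dimethylchroman-3-ol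
Product: 7 (3S)-8-bromo-3-(tert-butyldimethylsilyloxy)-5-methoxy-2,2-dimethylchroman
Conditions: TBSOTf (1.3 equiv), 2,6-lutidine (2 equiv), CH2Cl2, 0 °C
Reagents that add atoms: tert-butyldimethylsilyl trifluoromethanesulfonate (TBSOTf), CC(C)(C)[Si](C)(C)OS(=O)(=O)C(F)(F)F
Why: Silylation with the triflate should overcome the hindrance of the alcohol next to the quaternary carbon, and the silyl ether removes the acidic proton before the organolithium step.

**Step 5**
Reactants: 8 p-coumaric acid, (E)-3-(4-hydroxyphenyl)prop-2-enoic acid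
Product: 10 (E)-3-(4-hydroxyphenyl)-N-methoxy-N-methylprop-2-enamide, via benzotriazol-1-yl ester 9 (not isolated)
Conditions: MeNHOMe·HCl (1.2 equiv), EDC·HCl (1.2 equiv), HOBt (1.2 equiv), i-Pr2NEt (2.5 equiv), DMF, 0 °C to rt
Reagents that add atoms: N,O-dimethylhydroxylamine hydrochloride, CNOC.Cl
Why: Carbodiimide amidation through the benzotriazolyl active ester should acylate the amine much faster than the free phenol, and the E alkene is untouched.

**Step 6**
Reactants: 10 (E)-3-(4-hydroxyphenyl)-N-methoxy-N-methylprop-2-enamide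
Product: 11 (E)-3-[4-(tert-butyldimethylsilyloxy)phenyl]-N-methoxy-N-methylprop-2-enamide
Conditions: TBSCl (1.2 equiv), imidazole (2 equiv), DMF, rt
Reagents that add atoms: tert-butyldimethylsilyl chloride (TBSCl), CC(C)(C)[Si](C)(C)Cl
Why: Standard imidazole-mediated silylation masks the phenolic proton, which would otherwise quench the aryllithium.

**Step 7**
Reactants: 7 (3S)-8-bromo-3-(tert-butyldimethylsilyloxy)-5-methoxy-2,2-dimethylchroman; 11 (E)-3-[4-(tert-butyldimethylsilyloxy)phenyl]-N-methoxy-N-methylprop-2-enamide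
Product: 14 (E)-1-[(3S)-3-(tert-butyldimethylsilyloxy)-5-methoxy-2,2-dimethylchroman-8-yl]-3-[4-(tert-butyldimethylsilyloxy)phenyl]prop-2-en-1-one, via aryllithium 12 (not isolated), via lithium hemiaminal alkoxide 13 (not isolated)
Conditions: n-BuLi (1.05 equiv), THF, −78 °C; then 11 (1.1 equiv), −78 to −20 °C; sat. aq NH4Cl
Reagents that add atoms: none
Why: Bromine–lithium exchange at −78 °C should give aryllithium 12, which adds 1,2 to the Weinreb amide, and the chelated adduct 13 releases the enone only on quench (Weinreb ketone synthesis), so over-addition is avoided.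

**Step 8**
Reactants: 14 (E)-1-[(3S)-3-(tert-butyldimethylsilyloxy)-5-methoxy-2,2-dimethylchroman-8-yl]-3-[4-(tert-butyldimethylsilyloxy)phenyl]prop-2-en-1-one
Product: 15 (E)-1-[(3S)-3-hydroxy-5-methoxy-2,2-dimethylchroman-8-yl]-3-(4-hydroxyphenyl)prop-2-en-1-one (CNP0291031.1)
Conditions: Bu4NF (2.5 equiv), AcOH (2.5 equiv), THF, 0 °C to rt, light excluded
Reagents that add atoms: none
Why: Fluoride-driven cleavage of Si–O bonds should remove the aryl and the alkyl silyl ether in one operation, and the acetic acid buffer keeps the phenolic enone from standing as a free phenoxide.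

**Compound list**

1 | 2-bromo-5-methoxyphenol | COc1ccc(Br)c(O)c1 | starting material
2 | 3-chloro-3-methylbut-1-yne | CC(C)(Cl)C#C | starting material
3 | 1-bromo-4-methoxy-2-[(2-methylbut-3-yn-2-yl)oxy]benzene | COc1ccc(Br)c(OC(C)(C)C#C)c1 | intermediate
4 | [3-(2-bromo-5-methoxyphenoxy)-3-methyl-2-oxobutylidene]gold carbene, Me4-t-BuXPhos-ligated cation, triflimide salt | COc1ccc(Br)c(OC(C)(C)C(=O)C=[Au][P+](C(C)(C)C)(C(C)(C)C)c2c(C)c(C)c(C)c(C)c2-c2c(C(C)C)cc(C(C)C)cc2C(C)C)c1.O=S(=O)([N-]S(=O)(=O)C(F)(F)F)C(F)(F)F | intermediate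
5 | 8-bromo-5-methoxy-2,2-dimethylchroman-3-one | COc1ccc(Br)c2c1CC(=O)C(C)(C)O2 | intermediate
6 | (3S)-8-bromo-5-methoxy-2,2-dimethylchroman-3-ol | COc1ccc(Br)c2c1C[C@H](O)C(C)(C)O2 | intermediate
7 | (3S)-8-bromo-3-(tert-butyldimethylsilyloxy)-5-methoxy-2,2-dimethylchroman | COc1ccc(Br)c2c1C[C@H](O[Si](C)(C)C(C)(C)C)C(C)(C)O2 | intermediate
8 | p-coumaric acid, (E)-3-(4-hydroxyphenyl)prop-2-enoic acid | O=C(O)/C=C/c1ccc(O)cc1 | starting material
9 | benzotriazol-1-yl (E)-3-(4-hydroxyphenyl)prop-2-enoate | O=C(/C=C/c1ccc(O)cc1)On1nnc2ccccc21 | intermediate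
10 | (E)-3-(4-hydroxyphenyl)-N-methoxy-N-methylprop-2-enamide | CON(C)C(=O)/C=C/c1ccc(O)cc1 | intermediate
11 | (E)-3-[4-(tert-butyldimethylsilyloxy)phenyl]-N-methoxy-N-methylprop-2-enamide | CON(C)C(=O)/C=C/c1ccc(O[Si](C)(C)C(C)(C)C)cc1 | intermediate
12 | [(3S)-3-(tert-butyldimethylsilyloxy)-5-methoxy-2,2-dimethylchroman-8-yl]lithium | COc1ccc([Li])c2c1C[C@H](O[Si](C)(C)C(C)(C)C)C(C)(C)O2 | intermediate
13 | lithium alkoxide of the tetrahedral adduct of 12 and 11 (either configuration at the new carbinol carbon) | COc1ccc(C(O[Li])(N(C)OC)/C=C/c3ccc(O[Si](C)(C)C(C)(C)C)cc3)c2c1C[C@H](O[Si](C)(C)C(C)(C)C)C(C)(C)O2 | intermediate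
14 | (E)-1-[(3S)-3-(tert-butyldimethylsilyloxy)-5-methoxy-2,2-dimethylchroman-8-yl]-3-[4-(tert-butyldimethylsilyloxy)phenyl]prop-2-en-1-one | COc1ccc(C(=O)/C=C/c3ccc(O[Si](C)(C)C(C)(C)C)cc3)c2c1C[C@H](O[Si](C)(C)C(C)(C)C)C(C)(C)O2 | intermediate
15 | (E)-1-[(3S)-3-hydroxy-5-methoxy-2,2-dimethylchroman-8-yl]-3-(4-hydroxyphenyl)prop-2-en-1-one | COc1ccc(C(=O)/C=C/c2ccc(O)cc2)c2c1C[C@H](O)C(C)(C)O2 | target

**Step count**

Total: 8 steps. Longest linear sequence: 6 steps (steps 1, 2, 3, 4, 7, 8 from 2-bromo-5-methoxyphenol); steps 5 and 6 form the two-step side branch.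

**Steps most likely to fail**

Step 2. The carbene may be oxidised a second time by the N-oxide before the crowded C4a position, flanked by two oxygen substituents, can capture it, or gold-catalysed hydroarylation of the alkyne may outrun the oxidation. The fallback sets out from 3 and comes back to the route at 6. Heating 3 in N,N-diethylaniline at about 190 °C should bring about the aromatic Claisen rearrangement, [1,5]-hydrogen shift and 6π-electrocyclisation that give 8-bromo-5-methoxy-2,2-dimethyl-2H-chromene F1. Jacobsen–Katsuki epoxidation follows, with (S,S)-N,N'-bis(3,5-di-tert-butylsalicylidene)-1,2-cyclohexanediaminomanganese chloride, NaOCl and 4-phenylpyridine N-oxide in CH2Cl2 at 0 °C. This catalyst enantiomer is the one expected to give the (3S,4S)-oxides of 2,2-dimethylchromenes, here (3S,4S)-8-bromo-3,4-epoxy-5-methoxy-2,2-dimethylchroman F2. Hydride opening at the benzylic C4 with LiBHEt3 in THF at 0 °C leaves the C3–O bond untouched and should give 6 directly, so steps 2 and 3 are both bypassed.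

Step 7. The aryllithium may add in conjugate fashion to the cinnamoyl acceptor, or be quenched by proton transfer before it acylates. The fallback sets out from 7 and comes back to the route at 15. Bromine–lithium exchange as before, followed by N-methoxy-N-methylacetamide, should give the methyl ketone 1-[(3S)-3-(tert-butyldimethylsilyloxy)-5-methoxy-2,2-dimethylchroman-8-yl]ethan-1-one F3. Claisen–Schmidt condensation of this ketone with 4-(methoxymethoxy)benzaldehyde (KOH, EtOH, rt) should build the E enone as (E)-1-[(3S)-3-(tert-butyldimethylsilyloxy)-5-methoxy-2,2-dimethylchroman-8-yl]-3-[4-(methoxymethoxy)phenyl]prop-2-en-1-one F4. Treatment with HCl in MeOH at 40 °C should then remove the methoxymethyl and the silyl group together to give 15.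

Step 3. Facial discrimination may be poor, because both ketone flanks are sp3 carbons and the ring oxygen may compete for boron. The fallback sets out from 5 and comes back to the route at 6. NaBH4 in MeOH at 0 °C should give racemic 8-bromo-5-methoxy-2,2-dimethylchroman-3-ol F5. Acylation with (1S)-camphanic chloride (DMAP, pyridine, CH2Cl2) should give two diastereomeric esters, the (3S)-camphanate F6 and the (3R)-camphanate F7, to be separated by chromatography or crystallisation. Saponification of the (3S)-camphanate with LiOH in THF–MeOH–H2O, followed by acidic work-up, should release 6.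

**Further compounds**

F1 | step 2 | 8-bromo-5-methoxy-2,2-dimethyl-2H-chromene | COc1ccc(Br)c2c1C=CC(C)(C)O2
F2 | step 2 | (3S,4S)-8-bromo-3,4-epoxy-5-methoxy-2,2-dimethylchroman | COc1ccc(Br)c2c1[C@@H]3O[C@@H]3C(C)(C)O2
F3 | step 7 | 1-[(3S)-3-(tert-butyldimethylsilyloxy)-5-methoxy-2,2-dimethylchroman-8-yl]ethan-1-one | COc1ccc(C(C)=O)c2c1C[C@H](O[Si](C)(C)C(C)(C)C)C(C)(C)O2
F4 | step 7 | (E)-1-[(3S)-3-(tert-butyldimethylsilyloxy)-5-methoxy-2,2-dimethylchroman-8-yl]-3-[4-(methoxymethoxy)phenyl]prop-2-en-1-one | COc1ccc(C(=O)/C=C/c3ccc(OCOC)cc3)c2c1C[C@H](O[Si](C)(C)C(C)(C)C)C(C)(C)O2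
F5 | step 3 | racemic 8-bromo-5-methoxy-2,2-dimethylchroman-3-ol | COc1ccc(Br)c2c1CC(O)C(C)(C)O2
F6 | step 3 | (3S)-8-bromo-5-methoxy-2,2-dimethylchroman-3-yl (1S,4R)-camphanate | CC1(C)[C@@]2(C)CC[C@]1(C(=O)O[C@H]3Cc4c(OC)ccc(Br)c4OC3(C)C)OC2=O
F7 | step 3 | (3R)-8-bromo-5-methoxy-2,2-dimethylchroman-3-yl (1S,4R)-camphanate | CC1(C)[C@@]2(C)CC[C@]1(C(=O)O[C@@H]3Cc4c(OC)ccc(Br)c4OC3(C)C)OC2=O
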